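The constants of these flasks are not given, so a count of acid has to stand in for them, and the runs can test that count.

common to all: electrophile 0.050 M

| charge | free base | protonated nucleophile | scavenger | remark | time |
|---|---|---|---|---|---|
| beta | 0.059 M | 0.10 M | 0.075 M | run made earlier |  |
| delta | 0.066 M | 0.10 M | 0.075 M | run made earlier |  |
| zeta | 0.090 M | 0.10 M | 0.075 M | run made earlier |  |
| larch | 0.0500 M | 0.100 M | 0.0750 M |  | 8.0 h |
| cedar | 0.0650 M | 0.100 M | 0.0750 M |  | 8.0 h |
| oak | 0.0850 M | 0.100 M | 0.0750 M |  | 8.0 h |

- beta (time / h: electrophile / %, product / %): 1.50: 40.2, 59.8; 3.00: 29.3, 71.0; 5.00: 19.5, 80.6; 6.00: 15.5, 84.1; 8.00: 9.8, 90.4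
- delta (time / h: electrophile / %, product / %): 1.50: 35.4, 65.4; 3.00: 25.1, 75.1; 5.00: 15.8, 84.0; 6.00: 12.5, 87.5; 8.00: 7.8, 92.6
- zeta (time / h: electrophile / %, product / %): 1.50: 20.4, 79.2; 3.00: 11.9, 88.0; 5.00: 6.6, 94.0; 6.00: 4.6, 95.8; 8.00: 1.6, 98.2

(each reading ± 0.3 percentage points)

- a reading or a percentage of product counts all its forms, free or not

- part of the electrophile that has reacted at the end, larch
- part of the electrophile that has reacted at the end, cedar
- part of the electrophile that has reacted at the end, oak
- what raising the concentration of free base from its lowest to its highest value here does to the part of the electrophile that has reacted (changes below 5 percentage points count as none) (no change / it falls / it rises)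

Where does the fast stretch end? Suppose each electrophile reacted costs two acid-takers: one to free the nucleophile from the protonated nucleophile, one for the acid its reaction sets free. Free base would then carry the delta run to 66.0%, and its product reads 65.4% at 1.50 h, where the curve has already bent.

Does the flask stop there? No: delta reaches 92.6% of product at 8.00 h, more than that share, so a second, slower taker works, presumably the scavenger. The electrophile readings of delta from 3.00 h to 8.00 h give a time constant of 4.28 h.

So the rule is the acid ceiling: free base and scavenger charged, over twice the electrophile charged 125%. That is its value for larch; cedar has 140%. In larch the two takers together exceed twice the electrophile, so by this count the electrophile is the limiting reagent.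

How far then by 8.0 h? This reckoning starts the decay at 1.50 h from what free base leaves. It gives 89.1% for larch, 92.3% for cedar and 96.7% for oak, a rise of 7.6 percentage points.

The forecast gives 87.6%, 91.9% and 97.1%, and for the trend it rises, from a nearly straight line through the electrophile left at the last reading of the earlier runs against free base, with the words “I did not settle the mechanism, so I interpolate empirically”. For larch it stands lower than this reckoning, for oak higher.

Larch gives 86.9%, cedar 92.3%, oak 97.2%: it rises, by 10 points.

    electrophile + nucleophile → acid set free + product (k = 0.813 L mol⁻¹ min⁻¹)
    nucleophile + acid set free ⇌ protonated nucleophile, settled at all times (K = 1.10 × 10⁵ L mol⁻¹)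
    acid set free + free base ⇌ salt of the base, settled at all times (K = 4.30 × 10⁵ L mol⁻¹)
    crystals ⇌ product, rate k4*(cs4 - [product]) while solid is left; crystals form when [product] > cs4 (solubility = 0.650 mM, k = 0.604 min⁻¹)
    acid set free + free base ⇌ idle adduct, settled at all times (K = 16.4 L mol⁻¹)
    acid set free + scavenger → scavenged by-product (k = 13.4 L mol⁻¹ min⁻¹)

At 8.00 h larch holds 13% of its electrophile, less than the 44% of its scavenger, and at 80.0 h it shows 100% reacted, below its ceiling. Cedar charged with 0.20 M of electrophile has a ceiling of 35.0%. That flask gives 35.1% at 8.00 h, with 1.3% of its scavenger and 0.14% of its free base still unbound.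

Readings and results were computed on assumed constants; the scatter is artificial.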